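## Structural features

The target is a flavan-3,4-diol: a chroman in which ring A (a phloroglucinol unit) is fused to the pyran ring C through C4a–C8a, with a 4-hydroxyphenyl ring B on C2. Ring A carries a methyl ether at C5, a free phenol at C7 and a prenyl chain at C8, the carbon between the C7 oxygen and O1; only C6 bears hydrogen. C2, C3 and C4 are three adjacent stereocentres (2R,3S,4S): ring B and the C3 hydroxyl are trans, the C3 and C4 hydroxyls are cis. The C4 hydroxyl is benzylic to a trioxygenated ring and ionises readily with acid, the prenyl group next to a phenol cyclises under acid and reacts with every alkene oxidant, and the 4-hydroxyphenyl group can open ring C at C2 through a quinone methide. The real difficulty is to set three contiguous oxygenated centres, including a 3,4-cis relation that hydride reduction of a C4 ketone does not favour, without acid and without oxidants once the prenyl group is present. The key step exploits the anti arrangement of O1 and the hydroxyl across C2–C3, which is what results when the C8a phenol opens a trans C2–C3 oxirane at benzylic C2 with inversion. That oxirane can be made without an oxidant by joining C2 (a benzylic ylide carbon carrying ring B) to C3 (an aldehyde carbon that already carries C4 and ring A).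

## Logic of the disconnections

**26 to 23.** The O1–C2 bond and the four O–Si bonds are cut. The trans O1/OH pattern is the signature of an intramolecular opening of a trans oxirane at C2, so ring C and the C2 stereocentre are traded for an open chain. The forward step must attack C2 (6-endo) and not C3 (5-exo), must invert C2 cleanly, and must use no acid. The electron-rich ring B activates C2, the silyloxy group on C4 deactivates and shields C3, and fluoride is the only reagent needed.

**23 to 14 and 20.** The C2–C3 bond and the O–C2 bond of the oxirane are cut. This divides the molecule into a ring A half holding C3 and C4 and a ring B half holding C2, and it is the one way to make the oxirane that needs no oxidant, so the prenyl alkene is a spectator. Two stereocentres (C3, C2) are derived from one (C4). The forward step must attack one face of the aldehyde, must close to the trans oxirane, and must not epimerise the acidic C4–H.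

**20 to 18 and 19, then 17 and 15.** The S–C, C–Br and O–Si bonds are cut in turn. These are routine operations on a benzylic alcohol; the only demand is that the phenol, not the benzylic hydroxyl, is silylated.

**14 to 12 to 11.** The aldehyde carbon is taken back to the ester oxidation level and the C4 O–Si bond is cut. This places C4 in a configurationally robust hydroxy ester. The forward steps must stop the reduction at the aldehyde and must keep C4 intact.

**11 to 10.** The C4–H bond is cut, so that C4 comes from a planar ketone by enantioselective hydride transfer. The forward step must distinguish the faces of a ketone whose aryl group is twisted by two ortho oxygens.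

**10 to 9 to 8.** The ring A O–Si bonds are exchanged for acetal protecting groups. The acetals are needed to direct the metalations and need acid for removal. Acid is tolerable only while C4 is still a ketone, because afterwards C4–O is a trioxybenzylic position that ionises. The exchange is therefore placed here and must be mild enough to spare the prenyl group.

**8 to 5 and 6.** The C4a–C4 bond is cut. Because 5 has a mirror plane, its two remaining ring positions are equivalent and the bond can form at only one kind of carbon. The forward step must metalate the ring and not the benzylic-allylic CH2 of the prenyl chain, and must add only once to 6.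

**5 to 2 and 3, then 1.** The C8–prenyl bond and the two acetal O–C bonds are cut. The ring carbon between the two acetal oxygens of 2 is the preferred site of metalation, which fixes the prenyl group at C8 without isomers. Alkylation must take place at the primary carbon of 3.

## Other disconnections considered

**Alternative 1:** The cut is O1–C2 of a C4 ketone whose C2, C3 and C4 carbons and C3 stereocentre come from D-tyrosine A3 (diazotisation with retention, then acylation of a ring A organometallic to give the open-chain ketone A2). In the forward key step DDQ removes hydride from the benzylic CH2 of A2, para to the silyloxy group, and the ortho phenol captures the cation to give A1 with ring B trans to the C3 oxygen.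
- In its favour: C3 comes from the chiral pool with no dependence on the facial sense of a catalyst, and on this point it is better than the chosen plan. The ring closure is simple and the 2,3-trans relation is the thermodynamic one.
- Against it: the prenyl CH2 is itself a hydride donor towards DDQ, so C8 must carry bromine through the key step and the prenyl group must be introduced later by cross-coupling at a di-ortho-substituted carbon. C3–H lies between a ketone and the cationic C2 and can be lost as a proton, which would erase C3. The C4 ketone must be reduced at the end, and hydride reduction of such ketones tends to place the C4 hydroxyl trans to the C3 oxygen, the opposite of what is needed.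
- Comparison: both plans close ring C by forming O1–C2 at a para-oxygenated benzylic carbon, here through a cation under thermodynamic control and in the chosen plan by substitution with inversion. The chosen plan sets C4 first and lets it control C3, whereas this one must set C4 last against the substrate bias. Three steps follow A1 (reduction, prenylation, desilylation) against one after the key step of the chosen plan, so step economy is no better.

**Alternative 2:** The cut is C4–C4a. C3 and C4 come from a tartaric acid, the O1–C2 ether is already in place, and the N-hydroxyphthalimide ester A5 is the precursor. In the forward key step, cathodic reduction with NiBr2 and 4,4'-di-tert-butyl-2,2'-bipyridine generates the C4 dioxolanyl radical, which nickel joins to the aryl bromide carbon to give A4.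
- In its favour: the cis-fused dioxolane enforces the 3,4-cis relation at ring closure whatever the configuration of the radical precursor. This is at least the equal of, and probably more secure than, the Felkin–Anh control of the chosen plan. The conditions are reductive and spare the prenyl alkene.
- Against it: C2 must be set earlier in an open chain, and the O1–C2 ether must be made by substitution at an ionisation-prone para-silyloxybenzylic carbon with a hindered phenol. The aryl bromide is electron-rich and flanked by two oxygens, which slows oxidative addition at nickel. Six-membered ring closure by radical capture at nickel is far less tried than the intermolecular coupling. The C3 configuration requires the (S,S) acid A6, not the cheap natural enantiomer. Above all, the acetonide must be removed with acid at the end, which is exactly where C4 ionises and the prenyl group cyclises.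
- Comparison: the chosen plan ends with fluoride only and forms all its bonds by polar, well-precedented steps. The route to A5 is long and linear, so step economy is worse.

**Alternative 3:** The cuts are C4a–C4 and O1–C2 in one operation, from the symmetrical resorcinol A8 and the epoxy aldehyde A9. In the forward key step the titanium phenoxide formed with ClTi(OiPr)3 adds through its ortho carbon to the aldehyde, and the same phenol oxygen then opens the oxirane at C2 with inversion to give A7.
- In its favour: it is by far the shortest plan. Ring A needs no protecting groups, the symmetry of A8 removes any regiochemical question, and C2 and C3 come from a reagent-controlled asymmetric epoxidation carried out before the prenyl group is in the same molecule. On step economy and on the control of C2 and C3 it is better than the chosen plan.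
- Against it: C4 is created in the phenoxide–aldehyde addition, whose facial selectivity towards an epoxy aldehyde (chelated or not) is not secure. The C4 carbinol formed is an ortho-hydroxybenzylic alcohol on a phloroglucinol ring in the presence of a Lewis acidic titanium alkoxide, so ionisation to an ortho-quinone methide, epimerisation at C4 and a second arylation are all likely. The para-silyloxyphenyl oxirane of A9 is also prone to Lewis acid rearrangement.
- Comparison: the ring-closing event is the same as in the chosen plan, and on that point the two are equal. The difference is that the chosen plan sets C4 by catalytic reduction away from any Lewis acid and then uses it to direct C3, at the price of about twice as many steps.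

Key step: step 12

Remarks on the chemistry:
- Flavan numbering (O1, C2, C3, C4, C4a, C5–C8, C8a) is used for the corresponding atoms of all open-chain compounds. TBS is tert-butyldimethylsilyl, TIPS is triisopropylsilyl, MOM is methoxymethyl, prenyl is 3-methylbut-2-en-1-yl.
- In the ylide epoxidation the two bonds made are C2–C3 and O–C2. The C3–O bond of the oxirane is the former carbonyl bond of 14 and becomes the C3 hydroxyl of 26.
- The ring B phenol is carried as a TIPS ether, not a TBS ether, so that it is the last aryl silyl ether to leave.
- The S descriptor at C3 of 26 reads R in 25 only because a silylated C4 oxygen outranks C2; the geometry is unchanged.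

## Route

Step 1
Reactants: 1 5-methoxyresorcinol
Product: 2 1-methoxy-3,5-bis(methoxymethoxy)benzene
Conditions: MOMCl, i-Pr2NEt, CH2Cl2, 0 → 25 °C
Reagents that add atoms: chloromethyl methyl ether (MOMCl), COCCl
Why: O-alkylation of both phenols (acetal formation); the two MOM ethers are the ortho-directing groups for the two metalations that follow.

Step 2
Reactants: 2 1-methoxy-3,5-bis(methoxymethoxy)benzene; 3 prenyl bromide
Product: 5 5-methoxy-1,3-bis(methoxymethoxy)-2-(3-methylbut-2-en-1-yl)benzene, via aryllithium 4 (not isolated)
Conditions: n-BuLi, THF, 0 °C; CuI (10 mol%), 3, −78 → 25 °C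
Reagents that add atoms: none
Why: Directed ortho-metalation at the carbon flanked by both MOM ethers, then copper-assisted allylic substitution at the primary carbon of 3 (the other terminus is fully substituted). The product has a mirror plane, so its two remaining ring C–H positions are equivalent.

Step 3
Reactants: 5 5-methoxy-1,3-bis(methoxymethoxy)-2-(3-methylbut-2-en-1-yl)benzene; 6 diethyl oxalate
Product: 8 ethyl 2-[6-methoxy-2,4-bis(methoxymethoxy)-3-(3-methylbut-2-en-1-yl)phenyl]-2-oxoacetate, via aryllithium 7 (not isolated)
Conditions: n-BuLi, TMEDA, THF, −20 → 0 °C; added to 6 (3 equiv), THF, −78 °C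
Reagents that add atoms: none
Why: A second directed ortho-metalation, at the only kind of ring C–H left (between a MOM ether and the methyl ether), followed by acylation of the aryllithium with an oxalate diester. Inverse addition into excess 6 at −78 °C keeps the tetrahedral adduct intact and prevents double addition.

Step 4
Reactants: 8 ethyl 2-[6-methoxy-2,4-bis(methoxymethoxy)-3-(3-methylbut-2-en-1-yl)phenyl]-2-oxoacetate
Product: 9 ethyl 2-[2,4-dihydroxy-6-methoxy-3-(3-methylbut-2-en-1-yl)phenyl]-2-oxoacetate
Conditions: HCl (1.25 M in EtOH), 25 → 40 °C
Reagents that add atoms: none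
Why: Acid-catalysed acetal exchange removes both MOM groups while C4 is still a ketone, so no stereocentre or ionisable carbinol is exposed to acid. Ethanol keeps the ethyl ester, and dilute acid at low temperature is below what is needed for prenyl–phenol cyclisation.

Step 5
Reactants: 9 ethyl 2-[2,4-dihydroxy-6-methoxy-3-(3-methylbut-2-en-1-yl)phenyl]-2-oxoacetate
Product: 10 ethyl 2-[2,4-bis(tert-butyldimethylsilyloxy)-6-methoxy-3-(3-methylbut-2-en-1-yl)phenyl]-2-oxoacetate
Conditions: TBSOTf, 2,6-lutidine, CH2Cl2, 0 → 25 °C
Reagents that add atoms: tert-butyldimethylsilyl trifluoromethanesulfonate (TBSOTf), CC(C)(C)[Si](C)(C)OS(=O)(=O)C(F)(F)F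
Why: O-silylation of both phenols; the triflate is needed for the hydrogen-bonded, doubly flanked C8a hydroxyl. Silyl ethers are the only ring A protection that can later be removed without acid.

Step 6
Reactants: 10 ethyl 2-[2,4-bis(tert-butyldimethylsilyloxy)-6-methoxy-3-(3-methylbut-2-en-1-yl)phenyl]-2-oxoacetate
Product: 11 ethyl (S)-2-[2,4-bis(tert-butyldimethylsilyloxy)-6-methoxy-3-(3-methylbut-2-en-1-yl)phenyl]-2-hydroxyacetate
Conditions: RuCl(p-cymene)(TsDPEN) (2 mol%, the enantiomer that furnishes (S)-11), HCO2H/Et3N (5:2), CH2Cl2, 25 °C
Reagents that add atoms: none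
Why: Noyori-type asymmetric transfer hydrogenation of an aryl α-keto ester sets C4. With the aryl group in the site it occupies for aryl ketones and 1,2-diketones, the hand of the ligand decides which face of the ketone receives hydride. The configuration of the S alcohol should be confirmed here (Mosher esters), both antipodes of the catalyst being equally available, and the prenyl alkene is not touched.

Step 7
Reactants: 11 ethyl (S)-2-[2,4-bis(tert-butyldimethylsilyloxy)-6-methoxy-3-(3-methylbut-2-en-1-yl)phenyl]-2-hydroxyacetate
Product: 12 ethyl (S)-2-[2,4-bis(tert-butyldimethylsilyloxy)-6-methoxy-3-(3-methylbut-2-en-1-yl)phenyl]-2-(tert-butyldimethylsilyloxy)acetate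
Conditions: TBSOTf, 2,6-lutidine, CH2Cl2, −40 → 0 °C
Reagents that add atoms: tert-butyldimethylsilyl trifluoromethanesulfonate (TBSOTf), CC(C)(C)[Si](C)(C)OS(=O)(=O)C(F)(F)F
Why: O-silylation of the hindered secondary alcohol under buffered conditions that do not ionise C4. The bulky, non-chelating silyl ether is what the Felkin–Anh control of step 12 requires, and any aryl silyl ether lost in step 6 is restored here.

Step 8
Reactants: 12 ethyl (S)-2-[2,4-bis(tert-butyldimethylsilyloxy)-6-methoxy-3-(3-methylbut-2-en-1-yl)phenyl]-2-(tert-butyldimethylsilyloxy)acetate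
Product: 14 (S)-2-[2,4-bis(tert-butyldimethylsilyloxy)-6-methoxy-3-(3-methylbut-2-en-1-yl)phenyl]-2-(tert-butyldimethylsilyloxy)acetaldehyde, via aluminium hemiacetal 13 (not isolated)
Conditions: i-Bu2AlH (1.2 equiv), CH2Cl2, −78 °C; MeOH, aq. potassium sodium tartrate
Reagents that add atoms: none
Why: Partial reduction of an α-silyloxy ester. The tetrahedral aluminium hemiacetal is stable at −78 °C and releases the aldehyde only on work-up. The aldehyde is used without chromatography to protect the acidic C4–H.

Step 9
Reactants: 15 4-hydroxybenzyl alcohol
Product: 17 [4-(triisopropylsilyloxy)phenyl]methanol, via sodium phenolate 16 (not isolated)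
Conditions: NaH (1.0 equiv), THF/DMF, 0 °C; TIPSCl
Reagents that add atoms: chlorotriisopropylsilane (TIPSCl), CC(C)[Si](Cl)(C(C)C)C(C)C
Why: Selective O-silylation through the phenolate; one equivalent of base deprotonates only the phenol, which is about five pKa units more acidic than the benzylic alcohol.

Step 10
Reactants: 17 [4-(triisopropylsilyloxy)phenyl]methanol
Product: 18 4-(triisopropylsilyloxy)benzyl bromide
Conditions: CBr4, PPh3, CH2Cl2, 0 °C
Reagents that add atoms: carbon tetrabromide, BrC(Br)(Br)Br
Why: Appel bromination under neutral conditions that leave the aryl silyl ether intact; the reactive bromide is used directly.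

Step 11
Reactants: 18 4-(triisopropylsilyloxy)benzyl bromide; 19 tetrahydrothiophene
Product: 20 1-[4-(triisopropylsilyloxy)benzyl]tetrahydrothiophenium bromide
Conditions: acetone, 25 °C
Reagents that add atoms: none
Why: S-alkylation of the sulfide by an activated benzylic bromide (SN2); the salt separates from the medium.

Step 12
Reactants: 14 (S)-2-[2,4-bis(tert-butyldimethylsilyloxy)-6-methoxy-3-(3-methylbut-2-en-1-yl)phenyl]-2-(tert-butyldimethylsilyloxy)acetaldehyde; 20 1-[4-(triisopropylsilyloxy)benzyl]tetrahydrothiophenium bromide
Product: 23 (2S,3R)-2-[4-(triisopropylsilyloxy)phenyl]-3-{(S)-[2,4-bis(tert-butyldimethylsilyloxy)-6-methoxy-3-(3-methylbut-2-en-1-yl)phenyl](tert-butyldimethylsilyloxy)methyl}oxirane, via sulfonium ylide 21 (not isolated), via anti betaine 22 (not isolated)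
Conditions: 20 (1.3 equiv), LiN(SiMe3)2 (1.2 equiv), THF, −78 °C; then 14, −78 → −20 °C
Reagents that add atoms: none
Why: Deprotonation of 20 at the benzylic carbon gives the semi-stabilised ylide 21, which adds through carbon to the aldehyde carbon of 14 (C2–C3); in betaine 22 the alkoxide then displaces tetrahydrothiophene from C2 in a 3-exo-tet SN2 closure (O–C2), the C3–O bond of the oxirane being the old carbonyl bond. The closest known reaction type is the Corey–Chaykovsky epoxidation of aldehydes, α-oxygenated ones included, with benzylsulfonium ylides, which gives trans aryl oxiranes. C3 is controlled by C4: in the polar Felkin–Anh conformer the C4–OSi bond is antiperiplanar to the incoming ylide, ring A lies on the side of the carbonyl oxygen and hydrogen on the attack trajectory, so the Re face of the S aldehyde is attacked and the C3 oxygen ends up cis to the C4 oxygen in the later ring; the bulky silyl ether gives no chelate that would reverse this. C2 is controlled in the betaine: formation of the syn betaine is reversible and closure of the anti betaine is fast, which leads to the trans oxirane and hence to S at C2 once C3 is fixed. The step needs facial selectivity, trans selectivity, chemoselectivity and configurational stability of 14; the last two are secured because no oxidant is involved (prenyl alkene and silyl ethers are spectators) and because the ylide is pre-formed with a slight deficit of base at −78 °C, so that the acidic C4–H meets no free amide.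

Step 13
Reactants: 23 (2S,3R)-2-[4-(triisopropylsilyloxy)phenyl]-3-{(S)-[2,4-bis(tert-butyldimethylsilyloxy)-6-methoxy-3-(3-methylbut-2-en-1-yl)phenyl](tert-butyldimethylsilyloxy)methyl}oxirane
Product: 26 (2R,3S,4S)-2-(4-hydroxyphenyl)-5-methoxy-8-(3-methylbut-2-en-1-yl)chromane-3,4,7-triol (5-O-methyl-8-prenylafzelechin-4beta-ol), via epoxy bisphenol 24 (not isolated), via silylated flavan 25 (not isolated)
Conditions: Bu4NF/AcOH (1:1), THF, −20 → 0 °C; then Bu4NF, 25 °C
Reagents that add atoms: none
Why: Fluoride desilylation frees the ring A phenols first, and the C8a phenol opens the oxirane at the benzylic C2 (6-endo-tet, intramolecular epoxide opening with inversion), which sets C2 as R, trans to the C3 hydroxyl. C3 is deactivated and shielded by the C4 silyloxy group, which is the last to leave. Even a stepwise opening through a ring B quinone methide should converge on the same isomer, because the 2,3-cis product would place ring B syn-axial to the pseudoaxial C4 oxygen.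

## Compound list

1 | 5-methoxyresorcinol | COc1cc(O)cc(O)c1 | starting material
2 | 1-methoxy-3,5-bis(methoxymethoxy)benzene | COCOc1cc(OC)cc(OCOC)c1 | intermediate
3 | prenyl bromide (1-bromo-3-methylbut-2-ene) | CC(C)=CCBr | starting material
4 | [4-methoxy-2,6-bis(methoxymethoxy)phenyl]lithium | [Li]c1c(OCOC)cc(OC)cc1OCOC | intermediate (not isolated)
5 | 5-methoxy-1,3-bis(methoxymethoxy)-2-(3-methylbut-2-en-1-yl)benzene | COCOc1cc(OC)cc(OCOC)c1CC=C(C)C | intermediate
6 | diethyl oxalate | CCOC(=O)C(=O)OCC | starting material
7 | [6-methoxy-2,4-bis(methoxymethoxy)-3-(3-methylbut-2-en-1-yl)phenyl]lithium | [Li]c1c(OC)cc(OCOC)c(CC=C(C)C)c1OCOC | intermediate (not isolated)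
8 | ethyl 2-[6-methoxy-2,4-bis(methoxymethoxy)-3-(3-methylbut-2-en-1-yl)phenyl]-2-oxoacetate | CCOC(=O)C(=O)c1c(OC)cc(OCOC)c(CC=C(C)C)c1OCOC | intermediate
9 | ethyl 2-[2,4-dihydroxy-6-methoxy-3-(3-methylbut-2-en-1-yl)phenyl]-2-oxoacetate | CCOC(=O)C(=O)c1c(OC)cc(O)c(CC=C(C)C)c1O | intermediate
10 | ethyl 2-[2,4-bis(tert-butyldimethylsilyloxy)-6-methoxy-3-(3-methylbut-2-en-1-yl)phenyl]-2-oxoacetate | CCOC(=O)C(=O)c1c(OC)cc(O[Si](C)(C)C(C)(C)C)c(CC=C(C)C)c1O[Si](C)(C)C(C)(C)C | intermediate
11 | ethyl (S)-2-[2,4-bis(tert-butyldimethylsilyloxy)-6-methoxy-3-(3-methylbut-2-en-1-yl)phenyl]-2-hydroxyacetate | COc1cc(O[Si](C)(C)C(C)(C)C)c(CC=C(C)C)c(O[Si](C)(C)C(C)(C)C)c1[C@H](O)C(=O)OCC | intermediate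
12 | ethyl (S)-2-[2,4-bis(tert-butyldimethylsilyloxy)-6-methoxy-3-(3-methylbut-2-en-1-yl)phenyl]-2-(tert-butyldimethylsilyloxy)acetate | COc1cc(O[Si](C)(C)C(C)(C)C)c(CC=C(C)C)c(O[Si](C)(C)C(C)(C)C)c1[C@H](O[Si](C)(C)C(C)(C)C)C(=O)OCC | intermediate
13 | diisobutylaluminium hemiacetal of 12 (C4 S, acetal carbon undefined) | COc1cc(O[Si](C)(C)C(C)(C)C)c(CC=C(C)C)c(O[Si](C)(C)C(C)(C)C)c1[C@H](O[Si](C)(C)C(C)(C)C)C(OCC)O[Al](CC(C)C)CC(C)C | intermediate (not isolated)
14 | (S)-2-[2,4-bis(tert-butyldimethylsilyloxy)-6-methoxy-3-(3-methylbut-2-en-1-yl)phenyl]-2-(tert-butyldimethylsilyloxy)acetaldehyde | COc1cc(O[Si](C)(C)C(C)(C)C)c(CC=C(C)C)c(O[Si](C)(C)C(C)(C)C)c1[C@H](O[Si](C)(C)C(C)(C)C)C=O | intermediate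
15 | 4-hydroxybenzyl alcohol | OCc1ccc(O)cc1 | starting material
16 | sodium 4-(hydroxymethyl)phenolate | [Na+].[O-]c1ccc(CO)cc1 | intermediate (not isolated)
17 | [4-(triisopropylsilyloxy)phenyl]methanol | OCc1ccc(O[Si](C(C)C)(C(C)C)C(C)C)cc1 | intermediate
18 | 4-(triisopropylsilyloxy)benzyl bromide | BrCc1ccc(O[Si](C(C)C)(C(C)C)C(C)C)cc1 | intermediate
19 | tetrahydrothiophene | C1CCSC1 | starting material
20 | 1-[4-(triisopropylsilyloxy)benzyl]tetrahydrothiophenium bromide | C1CC[S+](Cc2ccc(O[Si](C(C)C)(C(C)C)C(C)C)cc2)C1.[Br-] | intermediate
21 | tetrahydrothiophenium [4-(triisopropylsilyloxy)phenyl]methylide | [CH-](c1ccc(O[Si](C(C)C)(C(C)C)C(C)C)cc1)[S+]1CCCC1 | intermediate (not isolated)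
22 | anti betaine from 14 and 21 (alkoxide at C3, sulfonium at C2; drawn as the zwitterion, lithium alkoxide in the flask) | COc1cc(O[Si](C)(C)C(C)(C)C)c(CC=C(C)C)c(O[Si](C)(C)C(C)(C)C)c1[C@H](O[Si](C)(C)C(C)(C)C)[C@H]([O-])[C@@H](c1ccc(O[Si](C(C)C)(C(C)C)C(C)C)cc1)[S+]1CCCC1 | intermediate (not isolated)
23 | (2S,3R)-2-[4-(triisopropylsilyloxy)phenyl]-3-{(S)-[2,4-bis(tert-butyldimethylsilyloxy)-6-methoxy-3-(3-methylbut-2-en-1-yl)phenyl](tert-butyldimethylsilyloxy)methyl}oxirane (trans oxirane) | COc1cc(O[Si](C)(C)C(C)(C)C)c(CC=C(C)C)c(O[Si](C)(C)C(C)(C)C)c1[C@H](O[Si](C)(C)C(C)(C)C)[C@@H]1O[C@H]1c1ccc(O[Si](C(C)C)(C(C)C)C(C)C)cc1 | intermediate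
24 | (2S,3R)-2-[4-(triisopropylsilyloxy)phenyl]-3-{(S)-(tert-butyldimethylsilyloxy)[2,4-dihydroxy-6-methoxy-3-(3-methylbut-2-en-1-yl)phenyl]methyl}oxirane | COc1cc(O)c(CC=C(C)C)c(O)c1[C@H](O[Si](C)(C)C(C)(C)C)[C@@H]1O[C@H]1c1ccc(O[Si](C(C)C)(C(C)C)C(C)C)cc1 | intermediate (not isolated)
25 | (2R,3R,4S)-4-(tert-butyldimethylsilyloxy)-5-methoxy-8-(3-methylbut-2-en-1-yl)-2-[4-(triisopropylsilyloxy)phenyl]chromane-3,7-diol (2,3-trans, 3,4-cis) | COc1cc(O)c(CC=C(C)C)c2c1[C@H](O[Si](C)(C)C(C)(C)C)[C@H](O)[C@@H](c1ccc(O[Si](C(C)C)(C(C)C)C(C)C)cc1)O2 | intermediate (not isolated)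
26 | (2R,3S,4S)-2-(4-hydroxyphenyl)-5-methoxy-8-(3-methylbut-2-en-1-yl)chromane-3,4,7-triol (5-O-methyl-8-prenylafzelechin-4beta-ol) | COc1cc(O)c(CC=C(C)C)c2c1[C@H](O)[C@H](O)[C@@H](c1ccc(O)cc1)O2 | target

## Step count and least certain steps

Total: 13 steps. Longest linear sequence: 10 steps (steps 1 to 8, 12 and 13); the ring B branch (steps 9 to 11) has 3 steps.

**Step 12 (key step).** The most likely failure is insufficient discrimination between the two faces of the aldehyde, together with leakage to the cis oxirane. The electron-rich ylide adds less reversibly than a simple benzylide, so the correction of the syn betaine is weaker, and the ylide is basic enough to abstract the C4–H of 14. Fallback, changing from substrate control to matched reagent control: bromide 18 is used to alkylate the C2-symmetric (2R,5R)-2,5-dimethylthiolane. This is taken here as the enantiomer that places S configuration at the ylide-derived carbon of trans aryl oxiranes. The product is (2R,5R)-2,5-dimethyl-1-[4-(triisopropylsilyloxy)benzyl]thiolanium bromide F1. Deprotonation with LiN(SiMe3)2 at −78 °C gives the chiral sulfonium ylide F2, which adds to 14 by way of the corresponding anti betaine F3 and closes to 23, where the route is rejoined. The sulfide then fixes the ylide face and reinforces the Felkin–Anh preference of 14.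

**Step 6.** The most likely failure is poor enantioface selection, because the aryl group of 10 is twisted out of the carbonyl plane by its two ortho oxygens and may not occupy the site on which the usual model rests. Fallback, changing from asymmetric catalysis to resolution: 10 is reduced with NaBH4 (MeOH/THF, −40 °C) to racemic ethyl 2-[2,4-bis(tert-butyldimethylsilyloxy)-6-methoxy-3-(3-methylbut-2-en-1-yl)phenyl]-2-hydroxyacetate F4. The enantiomers are separated by preparative chromatography on a chiral stationary phase, and the unwanted enantiomer is returned to 10 with Dess–Martin periodinane. The S enantiomer is 11, where the route is rejoined.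

**Step 13.** The most likely failure is loss of the ring B silyl group before ring closure, after which the oxirane can open through a quinone methide. Strict inversion at C2 then no longer holds, and solvolysis or rearrangement to a ketone can compete. Attack at C3 (5-exo) and slow removal of the hindered C4 silyl ether are lesser concerns. Fallback, separating ring closure from deprotection and closing as the phenoxide without fluoride (no new compound, F0): 23 is treated with K2CO3 in MeOH at 0 °C, which cleaves only the two ring A aryl TBS ethers and lets the C8a phenoxide close the ring, and the silylated flavan 25 is isolated. A separate buffered fluoride treatment (Bu4NF/AcOH, THF, 25 °C) then gives 26.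

**Step 3.** The most likely failure is deprotonation of the benzylic-allylic CH2 of the prenyl chain in competition with ring metalation, with double addition to the oxalate as a lesser risk. Fallback, changing from an aryl anion to electrophilic aromatic substitution: 5, whose two free ring positions are equivalent, is treated with ethyl glyoxylate and catalytic Sc(OTf)3 (CH2Cl2, −20 °C) in a Friedel–Crafts hydroxyalkylation. This gives racemic ethyl 2-hydroxy-2-[6-methoxy-2,4-bis(methoxymethoxy)-3-(3-methylbut-2-en-1-yl)phenyl]acetate F5, which is oxidised with Dess–Martin periodinane to 8, where the route is rejoined.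

**Step 8.** The most likely failure is over-reduction past the aldehyde and erosion of C4 by enolisation of the α-aryl-α-silyloxy aldehyde during work-up. Fallback, changing to a reduction–oxidation pair: 12 is reduced completely with LiBH4 (THF, 0 °C) to (S)-2-[2,4-bis(tert-butyldimethylsilyloxy)-6-methoxy-3-(3-methylbut-2-en-1-yl)phenyl]-2-(tert-butyldimethylsilyloxy)ethanol F6. This is oxidised with Dess–Martin periodinane buffered with NaHCO3 to 14, which is used at once in step 12.

## Further compounds

F1 | step 12 | (2R,5R)-2,5-dimethyl-1-[4-(triisopropylsilyloxy)benzyl]thiolanium bromide | C[C@@H]1CC[C@@H](C)[S+]1Cc1ccc(O[Si](C(C)C)(C(C)C)C(C)C)cc1.[Br-]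
F2 | step 12 | (2R,5R)-2,5-dimethylthiolanium [4-(triisopropylsilyloxy)phenyl]methylide | C[C@@H]1CC[C@@H](C)[S+]1[CH-]c1ccc(O[Si](C(C)C)(C(C)C)C(C)C)cc1
F3 | step 12 | anti betaine from 14 and F2 (drawn as the zwitterion) | COc1cc(O[Si](C)(C)C(C)(C)C)c(CC=C(C)C)c(O[Si](C)(C)C(C)(C)C)c1[C@H](O[Si](C)(C)C(C)(C)C)[C@H]([O-])[C@@H](c1ccc(O[Si](C(C)C)(C(C)C)C(C)C)cc1)[S+]1[C@H](C)CC[C@H]1C
F4 | step 6 | racemic ethyl 2-[2,4-bis(tert-butyldimethylsilyloxy)-6-methoxy-3-(3-methylbut-2-en-1-yl)phenyl]-2-hydroxyacetate | COc1cc(O[Si](C)(C)C(C)(C)C)c(CC=C(C)C)c(O[Si](C)(C)C(C)(C)C)c1C(O)C(=O)OCC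
F0 | step 13 | none | none
F5 | step 3 | racemic ethyl 2-hydroxy-2-[6-methoxy-2,4-bis(methoxymethoxy)-3-(3-methylbut-2-en-1-yl)phenyl]acetate | CCOC(=O)C(O)c1c(OC)cc(OCOC)c(CC=C(C)C)c1OCOC
F6 | step 8 | (S)-2-[2,4-bis(tert-butyldimethylsilyloxy)-6-methoxy-3-(3-methylbut-2-en-1-yl)phenyl]-2-(tert-butyldimethylsilyloxy)ethanol | COc1cc(O[Si](C)(C)C(C)(C)C)c(CC=C(C)C)c(O[Si](C)(C)C(C)(C)C)c1[C@H](O[Si](C)(C)C(C)(C)C)CO
A1 | alternative 1 | (2R,3R)-8-bromo-5-O-methyldihydrokaempferol tris(tert-butyldimethylsilyl) ether | COc1cc(O[Si](C)(C)C(C)(C)C)c(Br)c2c1C(=O)[C@H](O[Si](C)(C)C(C)(C)C)[C@@H](c1ccc(O[Si](C)(C)C(C)(C)C)cc1)O2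
A2 | alternative 1 | (R)-1-[3-bromo-4-(tert-butyldimethylsilyloxy)-2-hydroxy-6-methoxyphenyl]-2-(tert-butyldimethylsilyloxy)-3-[4-(tert-butyldimethylsilyloxy)phenyl]propan-1-one | COc1cc(O[Si](C)(C)C(C)(C)C)c(Br)c(O)c1C(=O)[C@H](O[Si](C)(C)C(C)(C)C)Cc1ccc(O[Si](C)(C)C(C)(C)C)cc1
A3 | alternative 1 | D-tyrosine | N[C@H](Cc1ccc(O)cc1)C(=O)O
A4 | alternative 2 | 3,4-O-isopropylidene-7,4'-bis-O-(tert-butyldimethylsilyl)-5-O-methyl-8-prenylafzelechin-4beta-ol | COc1cc(O[Si](C)(C)C(C)(C)C)c(CC=C(C)C)c2c1[C@@H]1OC(C)(C)O[C@@H]1[C@@H](c1ccc(O[Si](C)(C)C(C)(C)C)cc1)O2
A5 | alternative 2 | 1,3-dioxoisoindolin-2-yl (4S,5R)-5-{(R)-[2-bromo-5-(tert-butyldimethylsilyloxy)-3-methoxy-6-(3-methylbut-2-en-1-yl)phenoxy][4-(tert-butyldimethylsilyloxy)phenyl]methyl}-2,2-dimethyl-1,3-dioxolane-4-carboxylate | COc1cc(O[Si](C)(C)C(C)(C)C)c(CC=C(C)C)c(O[C@H](c2ccc(O[Si](C)(C)C(C)(C)C)cc2)[C@H]2OC(C)(C)O[C@@H]2C(=O)ON2C(=O)c3ccccc3C2=O)c1Br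
A6 | alternative 2 | (2S,3S)-tartaric acid | OC(=O)[C@@H](O)[C@H](O)C(=O)O
A7 | alternative 3 | 4'-O-(tert-butyldimethylsilyl)-5-O-methyl-8-prenylafzelechin-4beta-ol | COc1cc(O)c(CC=C(C)C)c2c1[C@H](O)[C@H](O)[C@@H](c1ccc(O[Si](C)(C)C(C)(C)C)cc1)O2
A8 | alternative 3 | 5-methoxy-2-(3-methylbut-2-en-1-yl)benzene-1,3-diol | COc1cc(O)c(CC=C(C)C)c(O)c1
A9 | alternative 3 | (2R,3S)-3-[4-(tert-butyldimethylsilyloxy)phenyl]oxirane-2-carbaldehyde | O=C[C@@H]1O[C@H]1c1ccc(O[Si](C)(C)C(C)(C)C)cc1
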